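Readings and results are calculated with made-up constants; the scatter is artificial.

- I began from a one-step world: L passes into G at one rate constant, each X begins one chain, and each chain grows until L is used. The length is then the ratio of charges, 35.7 for dusk and 57.1 for midnight.

| setting | Thursday's | dusk | midnight |
|---|---|---|---|
| L | 0.50 M | 0.50 M | 0.80 M |
| Q | 0.015 M | 0.0150 M | 0.0150 M |
| X | 21 mM | 14 mM | 14 mM |
| remark | run made earlier |  |  |
| time |  | 2.5 d | 2.5 d |

- Thursday's (time / h: G / %, L / %): 2.50: 22, 80; 8.00: 52, 47; 15.0: 69, 30; 20.0: 77, 21

(standard deviation of a reading: 1.5 percentage points)

- which of the two ends with the longer chains by the average number of monomer units in a chain (chains begun, living or dead) ("neither" if they lie within 10%) (dusk / midnight / neither)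
- average number of monomer units in a chain (chains begun, living or dead) at the end, dusk
- average number of monomer units in a chain (chains begun, living or dead) at the end, midnight

- From the last reading of Thursday's run I took a first-order constant of 0.0780 h⁻¹ for L, a reading with its scatter. That gives a half-life of 8.88 h, shorter than the 2.5 d planned, so in this world time was not what the next run hung on.
- The question was the cut in X. Thursday's readings do not show what Q does, but I suspected that each Q stops one growing end, which makes a small difference between two larger charges the thing to watch.
- For dusk and midnight I reckoned −1.00 mM as the margin, the charge of X minus the charge of Q, against 6.00 mM for Thursday's run. The sign changes, so with my suspicion right, growing ends could be stopped and L left over, and the one-step lengths shrink by the share of L unused.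
- I decided to run both recipes as written; the two differ in the L charge. My own reckoning had midnight leading by the ratio of L charges, 1.60.
- The forecast named midnight, with 30 for dusk and 48 for midnight, below my one-step lengths, and it said plainly: “Chain count is a guess”.
- The flasks gave midnight as the longer, with 17.0 in dusk and 26.9 in midnight, so the forecast stood high by a factor 1.76. At 2.50 d, 57.0% of the L remained in dusk and 57.7% in midnight.

    L + X → E + G (k = 0.0199 L mol⁻¹ min⁻¹)
    L + E → G + E, rate k2*[E]*[L] (k = 0.271 L mol⁻¹ min⁻¹)
    E + Q → Z (k = 0.920 L mol⁻¹ min⁻¹)
    L + X → J (k = 0.00235 L mol⁻¹ min⁻¹)

- In dusk the half-life of E against Q, 0.076 d at 0.164 d, was shorter than the 2.5 d of the run, and with the margin at −1.00 mM the end found X, the limiting reagent, at 0% of its charge, Q at 16.5% of its charge and E at 8.68 × 10⁻⁷ M. In a further flask, dusk with 0.024 M of X and so a margin of 9.00 mM, the end found Q at 0% of its charge, E at 0.00641 M and G at 99.3% of the L charged.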